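The easy step was to take logarithms of the intermediate C readings of the larch run, which had twice the reagent of the flask, and to lay a line back to zero time.

| setting | larch | flask |
|---|---|---|
| starting material | 0.10 M | 0.10 M |
| reagent | 2.4 equiv | 1.20 equiv |
| remark | run made earlier |  |
| time |  | 80 min |

larch run (percent of the starting material charged)

| time / min | intermediate C / % | product / % |
|---|---|---|
| 2.00 | 42.5 | 9.5 |
| 6.00 | 19.1 | 34.0 |
| 10.0 | 9.8 | 49.5 |
| 15.0 | 4.1 | 58.5 |

(readings scatter by 0.5 percentage points)

- time, not beyond 80 min, at which the flask holds most intermediate C
- the amount of intermediate C, in percent of the starting material charged, at that time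



I drew that line two ways. The first pair of readings gave 63.4% of the charge at zero time and the last pair gave 56.0%, and I judged that the last pair cheats, since its scatter of 0.5 percentage points on a reading of 4.1% is carried back 15.0 min from a span of 5.00 min, so I kept the first value.

I then assumed that this amount was a balance (a pre-equilibrium) of starting material and reagent with intermediate C, the rest of the charge being free starting material. At balance the forward and back rates are equal, and their ratio loses time, which left 9.81 L mol⁻¹ for [intermediate C]/([starting material][reagent]), the holding quotient. Applied to the flask's charge, with each intermediate C costing one reagent, it gave me a peak of 43.0%, and since intermediate C in the larch run fell from its first reading on, I placed the flask's peak before 2.00 min, though that was a judgement carried over from a run with more reagent.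

The forecast differed from my reckoning: it gave 51% at 5 min, more than mine and later, holding that “the first step is fast and finished by about 2 min”.

The flask peaked at 38.4% after 0.856 min, with 43.6% starting material, 14.8% intermediate A and 52.4% of the reagent's own charge beside it, a quotient of 14.0 L mol⁻¹ against my 9.81 L mol⁻¹.

    reagent + intermediate B ⇌ product (K = 23.0 L mol⁻¹, k = 0.210 L mol⁻¹ s⁻¹)
    starting material + reagent ⇌ intermediate C (K = 14.0 L mol⁻¹, k = 0.280 L mol⁻¹ s⁻¹)
    intermediate A → intermediate B (k = 0.00630 s⁻¹)
    starting material + reagent → intermediate A (k = 0.0730 L mol⁻¹ s⁻¹)

In the flask the forward rate to intermediate A stood at 0.26 of the forward rate to intermediate C at the start and at 0.26 of it at 80.0 min. In a neighbour flask, like the flask but with 0.300 equiv of reagent, my 9.81 L mol⁻¹ gives 13.7%, and that neighbour flask's peak was 12.6%.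

(Readings and results stem from a simulated flask for substances that don't exist; the scatter is artificial.)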